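Temperature was the first setting I could turn, and by hand a hotter flask should carry E through its maximum sooner. In the blue run at 85 °C, the readings of E went from 9% at 4.00 h to 12% at 20.0 h and 18% at 48.0 h, each with a scatter of 1.5 percentage points. In the red run at 115 °C, it fell from 24% at 2.00 h to 5% at 12.0 h, though that run also held more G. Time, the second setting, should act the same way, and the new flasks are all read at 20 h.

common to all: D 0.10 M

| flask | G | temperature | remark | time |
|---|---|---|---|---|
| blue | 0.20 M | 85 °C | run made earlier |  |
| red | 0.45 M | 115 °C | run made earlier |  |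
| gamma | 0.300 M | 115 °C |  | 20 h |
| delta | 0.300 M | 90 °C |  | 20 h |
| epsilon | 0.300 M | 140 °C |  | 20 h |

| blue: time / h | blue: E / % | red: time / h | red: E / % |
|---|---|---|---|
| 4.00 | 9 | 2.00 | 24 |
| 6.00 | 10 | 4.00 | 14 |
| 12.0 | 12 | 6.00 | 10 |
| 20.0 | 12 | 8.00 | 7 |
| 40.0 | 16 | 10.0 | 5 |
| 48.0 | 18 | 12.0 | 5 |

(scatter of a reading: 1.5 percentage points)

- the flask with the highest amount of E, in percent of the D charged ("all alike" if they lie within 1.5 percentage points) (gamma / delta / epsilon / all alike)
- final E, as a percentage of the D charged, in gamma
- final E, as a percentage of the D charged, in delta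
- final E, as a percentage of the D charged, in epsilon

The amount of G was the third setting, and I reckoned it from the balance of D, the reagent charged in the smaller amount. If each step from D onward takes one G, the mean number of G bound per D charged cannot pass cG/cD. I call this ratio the G budget, and for the new flasks it is 3.00, against 2.00 in blue and 4.50 in red. If G is what moves E onward, then E stops changing once the budget is spent. My reckoning gave an order rather than a figure: delta, close to blue, should hold the most E at that time, while epsilon, the hottest, should use up its budget and stop.

The forecast named delta as highest, with 19% there, 7% in gamma and 7% in epsilon, and it placed delta “still before the peak”.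

Delta did hold the most E, 15.0%, against 7.15% in gamma and 8.14% in epsilon, so the forecast's order stood and its figures lay within tolerance. But E in delta had already come down from 16.6% at 10.0 h, so at 20.0 h delta was past its maximum. Gamma read earlier, at 8.0 h, gave 13.4%, still below delta's value.

    G + E → Z + J (k = 0.590 M⁻¹ h⁻¹, Ea = 70.0 kJ mol⁻¹)
    G + Z → X + J (k = 0.280 M⁻¹ h⁻¹, Ea = 105 kJ mol⁻¹)
    D + G → E + J (k = 0.160 M⁻¹ h⁻¹, Ea = 90.0 kJ mol⁻¹)
    G + X → Q + J (k = 0.0650 M⁻¹ h⁻¹, Ea = 100 kJ mol⁻¹)
    (constants at 90 °C)

D can take 4 G, more than the budget, so G is the limiting reagent despite its excess over D. Epsilon had come to rest: at 20.0 h G stood at 0.0214% of its charge, J at 0.300 M equals 3.00 per D charged, and E was still 8.13% at 200 h. Gamma had not: its 0.271 M of J is 2.71 per D, with 9.8% of G left, and at 200 h E had fallen to 4.68%. Delta, with 63% of its G left, moved furthest, reaching 3.13% of E at 200 h.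

The numbers in the tables are calculated for an exercise; scatter was added.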